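## Retrosynthetic overview

- Numbering (bicyclo[3.3.1]non-2-ene): C1 (CHO bridgehead), C2=C3 (enal), C4, C5 (methyl bridgehead), C6, C7, C8 (side-chain carbon), C9 (OAc bridge); ring A = C1–C5 + C9, ring B = C5–C9 + C1. Both aldehydes come from a 2-ene-1,4-diol (Swern oxidation); the 9-acetate comes from a C9 ketone (face-selective hydride, acetylation).
- Ring A is opened at C1–C2: bridged aldol of a β-keto ester onto an α-keto ester, then dehydration to the C2=C3 ester. This leaves a cyclohexanone (ring B) carrying a 1,5-diketone.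
- Key disconnection: C9–C5 and C3–C4 by an intramolecular de Mayo reaction (enol–alkene [2+2] photocycloaddition, then retro-aldol) of an acyclic enolised 2,4-dioxo ester that carries an isopropenyl group. It closes ring B, creates the quaternary C5 and delivers the 1,5-diketone.
- Enabling feature: C9 (the oxygen-bearing bridge carbon) and C2 are 1,5-related through C5(CH3)–C4H2–C3, a 1,5-dicarbonyl retron in which C5–C4 is a former C=C and C9/C3 a former enol C=C. C5 lies four atoms (C1, C8, C7, C6) from C9, so the tethered cycloaddition is six-membered.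
- The acyclic precursor comes from (R)-citronellic acid (side-chain stereocentre bought); C8 is set by Evans alkylation; C5, C1 and C9 are relayed from C8. Ring order: B (step 8), then A (step 9).

Key step: step 8

Remark: the target is taken as the (1R,5R,8S,9R)-isomer with a (2R) side chain, as encoded by its SMILES; enolates and other activated species generated in situ by bases or coupling reagents are treated as part of a step, and only discrete intermediates of telescoped steps are numbered.

## Route

Step 1
Reactants: 1 (R)-citronellic acid; 2 (R)-4-benzyloxazolidin-2-one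
Product: 3 (4R)-4-benzyl-3-[(3R)-3,7-dimethyloct-6-enoyl]oxazolidin-2-one
Conditions: DCC, DMAP (cat.), CH2Cl2, 0 °C → rt
Reagents that add atoms: none
Why: Carbodiimide/DMAP N-acylation (Steglich-type coupling) of the oxazolidinone by the acid should give the imide without touching the C3 stereocentre or the alkene.

Step 2
Reactants: 3 imide; 4 tert-butyl bromoacetate
Product: 5 tert-butyl (3R,4R)-3-[(4R)-4-benzyl-2-oxooxazolidine-3-carbonyl]-4,8-dimethylnon-7-enoate
Conditions: NaN(SiMe3)2, THF, −78 °C; then 4, −78 → −40 °C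
Reagents that add atoms: none
Why: Evans alkylation: the chelated Z sodium enolate should be alkylated by the reactive bromoacetate on the face opposite to the benzyl group, which sets the future C8 stereocentre under auxiliary control.

Step 3
Reactants: 5 alkylated imide
Product: 6 tert-butyl (3R,4R)-3-(hydroxymethyl)-4,8-dimethylnon-7-enoate
Conditions: LiBH4, MeOH (1 equiv), THF, 0 °C
Reagents that add atoms: none
Why: Reductive removal of the auxiliary: LiBH4 should reduce the activated imide carbonyl to the primary alcohol while the tert-butyl ester survives, and the auxiliary is recovered.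

Step 4
Reactants: 6 alcohol
Product: 7 tert-butyl (3R,4R)-3-(iodomethyl)-4,8-dimethylnon-7-enoate
Conditions: I2, PPh3, imidazole, CH2Cl2, 0 °C → rt
Reagents that add atoms: iodine, II
Why: Appel-type iodination of the primary alcohol (SN2 at a CH2 group, no stereocentre involved) should outrun lactonisation onto the tert-butyl ester.

Step 5
Reactants: 7 iodide; 8 2-methylallylmagnesium chloride
Product: 9 tert-butyl (3R)-6-methyl-3-[(2R)-6-methylhept-5-en-2-yl]hept-6-enoate
Conditions: 8 (2 equiv), CuI (10 mol %), THF, −30 → 0 °C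
Reagents that add atoms: none
Why: Copper-catalysed sp3–sp3 cross-coupling of the primary iodide with the allylic Grignard reagent installs the isopropenyl terminus; the symmetrical 2-methylallyl unit makes SN2 versus SN2' attack irrelevant and the tert-butyl ester should resist the Grignard reagent at low temperature.

Step 6
Reactants: 9 ester; 10 N-acetylimidazole
Product: 11 tert-butyl (3S)-2-acetyl-6-methyl-3-[(2R)-6-methylhept-5-en-2-yl]hept-6-enoate (C2 epimers)
Conditions: LiN(iPr)2, THF, −78 °C; then 10, −78 → 0 °C; aq. NH4Cl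
Reagents that add atoms: none
Why: Crossed Claisen acylation of the lithium ester enolate by the acyl imidazole should give the β-keto ester; the new C2 centre is enolisable and its configuration does not matter.

Step 7
Reactants: 11 β-keto ester; 12 dimethyl oxalate
Product: 13 methyl (6S)-5-(tert-butoxycarbonyl)-9-methyl-6-[(2R)-6-methylhept-5-en-2-yl]-2,4-dioxodec-9-enoate (C5 epimers; chelated enol)
Conditions: LiN(iPr)2 (3.2 equiv), THF, −78 → 0 °C; then 12, −78 → −20 °C; 1 M HCl
Reagents that add atoms: none
Why: Claisen condensation of the β-keto ester dianion at its terminal (γ) carbanion with dimethyl oxalate should give the 2,4-dioxo ester, which should exist as the hydrogen-bonded enol needed for the photoreaction.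

Step 8
Reactants: 13 enolised 2,4-dioxo ester
Product: 15 tert-butyl (3R,6S)-3-(4-methoxy-3,4-dioxobutyl)-3-methyl-6-[(2R)-6-methylhept-5-en-2-yl]-2-oxocyclohexane-1-carboxylate (C1 epimers), via cyclobutanol photoadduct 14 (not isolated)
Conditions: hν (350 nm, Pyrex), degassed MeCN (5 mM), 20 °C
Reagents that add atoms: none
Why: Excitation of the hydrogen-bonded enol (C9(OH)=C3–C2=O enone chromophore) should lead, through the triplet, to bonding of C9 to the internal alkene carbon C5 and then of C3 to C4, and the resulting cis-fused bicyclo[4.2.0]octan-1-ol 14 (a β-hydroxy ketone in a strained ring) should fragment by retro-aldol cleavage of the C9–C3 bond to the 1,5-diketone. The closest known reaction type is the intramolecular de Mayo reaction of enolised 1,3-diketones and 2,4-dioxo esters with tethered alkenes. Ring B is closed through the C9–C5 bond in a six-membered (1,6, exo) mode, the four-membered ring is transient, and the net result is insertion of the C5=C4 unit into the C9–C3 bond. The new quaternary stereocentre C5 is controlled by C8: in the chair-like transition state the side chain on C8, the C5 methyl group and the bulky enone arm on C9 should be equatorial, which places C4 axial and cis to the C8 side chain, while C1 stays enolisable and is set in step 9. The step needs regioselectivity (C9–C5/C3–C4 in place of the crossed mode, reaction through the other enol tautomer or reaction at the side-chain alkene); the four-atom tether C1–C8–C7–C6 between C9 and C5 secures it, because only this pairing closes a six-membered ring and the alternatives need seven- or eight-membered rings.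

Step 9
Reactants: 15 cyclohexanone 1,5-diketone
Product: 17 1-tert-butyl 2-methyl (1R,5R,8S)-5-methyl-8-[(2R)-6-methylhept-5-en-2-yl]-9-oxobicyclo[3.3.1]non-2-ene-1,2-dicarboxylate, via bridged ketol 16 (not isolated)
Conditions: DBU (0.2 equiv), CH2Cl2, 0 °C → rt; then pyridine, SOCl2, 0 °C
Reagents that add atoms: none
Why: Intramolecular aldol addition of the β-keto ester carbon C1 to the electrophilic α-keto ester carbonyl C2 should close ring A in a 6-(enolexo)-exo-trig mode, which is only possible with the C5 chain and the new C1–C2 bond cis-diaxial on ring B and therefore fixes C1; SOCl2/pyridine should then dehydrate the tertiary α-hydroxy ester by E2 elimination toward C3, the only carbon that bears β-hydrogens.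

Step 10
Reactants: 17 bicyclic keto diester
Product: 18 (1S,5R,8S,9R)-1,2-bis(hydroxymethyl)-5-methyl-8-[(2R)-6-methylhept-5-en-2-yl]bicyclo[3.3.1]non-2-en-9-ol
Conditions: iBu2AlH (excess), CH2Cl2, −78 °C → rt; aq. potassium sodium tartrate
Reagents that add atoms: none
Why: Hydride reduction: iBu2AlH should attack the C9 ketone from the less hindered face over the unsaturated ring A (the axial hydrogens on C6 and C8 shield the other face), giving the 9-hydroxyl syn to the saturated bridge, and should reduce both esters to primary alcohols with 1,2-selectivity at the enoate.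

Step 11
Reactants: 18 triol
Product: 20 (1S,5R,8S,9R)-1,2-bis{[tert-butyl(dimethyl)silyl]oxymethyl}-5-methyl-8-[(2R)-6-methylhept-5-en-2-yl]bicyclo[3.3.1]non-2-en-9-yl acetate, via bis-silyl ether 19 (not isolated)
Conditions: TBSCl (2.3 equiv), imidazole, CH2Cl2, 0 °C → rt; then Ac2O, pyridine, DMAP, 40 °C
Reagents that add atoms: tert-butyldimethylsilyl chloride, CC(C)(C)[Si](C)(C)Cl; acetic anhydride, CC(=O)OC(C)=O
Why: Silylation should discriminate the two primary hydroxyls from the very hindered C9 hydroxyl (flanked by two quaternary carbons), which is then acetylated by DMAP-catalysed acyl transfer.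

Step 12
Reactants: 20 bis-silyl ether acetate
Product: 21 (1S,5R,8S,9R)-1,2-bis(hydroxymethyl)-5-methyl-8-[(2R)-6-methylhept-5-en-2-yl]bicyclo[3.3.1]non-2-en-9-yl acetate
Conditions: HF·pyridine, pyridine, THF, 0 °C → rt
Reagents that add atoms: none
Why: Fluoride-mediated desilylation under buffered, non-basic conditions should free both primary alcohols and avoid 1,3-acyl migration from O9 to the neighbouring hydroxymethyl group.

Step 13
Reactants: 21 diol acetate
Product: 22 (1R,5R,8S,9R)-1,2-diformyl-5-methyl-8-[(2R)-6-methylhept-5-en-2-yl]bicyclo[3.3.1]non-2-en-9-yl acetate (target)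
Conditions: (COCl)2, DMSO, CH2Cl2, −78 °C; then Et3N, −78 → 0 °C
Reagents that add atoms: none
Why: Swern oxidation should convert both primary alcohols of the 2-ene-1,4-diol into the 1,4-dialdehyde at low temperature without lactol or lactone formation, and no α-epimerisable centre is present because C1 is quaternary.

## Compound list

1 | (R)-citronellic acid [(3R)-3,7-dimethyloct-6-enoic acid] | C[C@H](CCC=C(C)C)CC(=O)O | starting material
2 | (R)-4-benzyloxazolidin-2-one | O=C1N[C@H](Cc2ccccc2)CO1 | starting material
3 | (4R)-4-benzyl-3-[(3R)-3,7-dimethyloct-6-enoyl]oxazolidin-2-one | O=C(C[C@H](C)CCC=C(C)C)N1[C@H](Cc2ccccc2)COC1=O | intermediate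
4 | tert-butyl bromoacetate | CC(C)(C)OC(=O)CBr | starting material
5 | tert-butyl (3R,4R)-3-[(4R)-4-benzyl-2-oxooxazolidine-3-carbonyl]-4,8-dimethylnon-7-enoate | CC(C)(C)OC(=O)C[C@H]([C@H](C)CCC=C(C)C)C(=O)N1[C@H](Cc2ccccc2)COC1=O | intermediate
6 | tert-butyl (3R,4R)-3-(hydroxymethyl)-4,8-dimethylnon-7-enoate | CC(C)(C)OC(=O)C[C@H]([C@H](C)CCC=C(C)C)CO | intermediate
7 | tert-butyl (3R,4R)-3-(iodomethyl)-4,8-dimethylnon-7-enoate | CC(C)(C)OC(=O)C[C@H]([C@H](C)CCC=C(C)C)CI | intermediate
8 | 2-methylallylmagnesium chloride | CC(=C)C[Mg]Cl | starting material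
9 | tert-butyl (3R)-6-methyl-3-[(2R)-6-methylhept-5-en-2-yl]hept-6-enoate | CC(C)(C)OC(=O)C[C@H]([C@H](C)CCC=C(C)C)CCC(C)=C | intermediate
10 | N-acetylimidazole | CC(=O)n1ccnc1 | starting material
11 | tert-butyl (3S)-2-acetyl-6-methyl-3-[(2R)-6-methylhept-5-en-2-yl]hept-6-enoate (C2 epimers) | CC(=O)C(C(=O)OC(C)(C)C)[C@H]([C@H](C)CCC=C(C)C)CCC(C)=C | intermediate
12 | dimethyl oxalate | COC(=O)C(=O)OC | starting material
13 | methyl (6S)-5-(tert-butoxycarbonyl)-9-methyl-6-[(2R)-6-methylhept-5-en-2-yl]-2,4-dioxodec-9-enoate (C5 epimers; drawn as the keto tautomer, reacts as the C4 enol) | COC(=O)C(=O)CC(=O)C(C(=O)OC(C)(C)C)[C@H]([C@H](C)CCC=C(C)C)CCC(C)=C | intermediate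
14 | cyclobutanol photoadduct: tert-butyl 1-hydroxy-8-(2-methoxy-2-oxoacetyl)-6-methyl-3-[(2R)-6-methylhept-5-en-2-yl]bicyclo[4.2.0]octane-2-carboxylate (cis-fused; C1, C2, C8 not specified) | OC12C(C(=O)OC(C)(C)C)[C@H]([C@H](C)CCC=C(C)C)CC[C@]1(C)CC2C(=O)C(=O)OC | intermediate (not isolated)
15 | tert-butyl (3R,6S)-3-(4-methoxy-3,4-dioxobutyl)-3-methyl-6-[(2R)-6-methylhept-5-en-2-yl]-2-oxocyclohexane-1-carboxylate (C1 epimers; dioxobutyl chain cis to the C6 side chain) | O=C1[C@@](C)(CCC(=O)C(=O)OC)CC[C@@H]([C@H](C)CCC=C(C)C)C1C(=O)OC(C)(C)C | intermediate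
16 | bridged ketol: 1-tert-butyl 2-methyl (1R,5R,8S)-2-hydroxy-5-methyl-8-[(2R)-6-methylhept-5-en-2-yl]-9-oxobicyclo[3.3.1]nonane-1,2-dicarboxylate (C2 epimers) | O=C1[C@@]2(C)CCC(O)(C(=O)OC)[C@]1(C(=O)OC(C)(C)C)[C@H]([C@H](C)CCC=C(C)C)CC2 | intermediate (not isolated)
17 | 1-tert-butyl 2-methyl (1R,5R,8S)-5-methyl-8-[(2R)-6-methylhept-5-en-2-yl]-9-oxobicyclo[3.3.1]non-2-ene-1,2-dicarboxylate | O=C1[C@@]2(C)CC=C(C(=O)OC)[C@]1(C(=O)OC(C)(C)C)[C@H]([C@H](C)CCC=C(C)C)CC2 | intermediate
18 | (1S,5R,8S,9R)-1,2-bis(hydroxymethyl)-5-methyl-8-[(2R)-6-methylhept-5-en-2-yl]bicyclo[3.3.1]non-2-en-9-ol (9-OH syn to the C6–C8 bridge) | O[C@@H]1[C@@]2(C)CC=C(CO)[C@]1(CO)[C@H]([C@H](C)CCC=C(C)C)CC2 | intermediate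
19 | bis-silyl ether: (1S,5R,8S,9R)-1,2-bis{[tert-butyl(dimethyl)silyl]oxymethyl}-5-methyl-8-[(2R)-6-methylhept-5-en-2-yl]bicyclo[3.3.1]non-2-en-9-ol | O[C@@H]1[C@@]2(C)CC=C(CO[Si](C)(C)C(C)(C)C)[C@]1(CO[Si](C)(C)C(C)(C)C)[C@H]([C@H](C)CCC=C(C)C)CC2 | intermediate (not isolated)
20 | (1S,5R,8S,9R)-1,2-bis{[tert-butyl(dimethyl)silyl]oxymethyl}-5-methyl-8-[(2R)-6-methylhept-5-en-2-yl]bicyclo[3.3.1]non-2-en-9-yl acetate | CC(=O)O[C@@H]1[C@@]2(C)CC=C(CO[Si](C)(C)C(C)(C)C)[C@]1(CO[Si](C)(C)C(C)(C)C)[C@H]([C@H](C)CCC=C(C)C)CC2 | intermediate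
21 | (1S,5R,8S,9R)-1,2-bis(hydroxymethyl)-5-methyl-8-[(2R)-6-methylhept-5-en-2-yl]bicyclo[3.3.1]non-2-en-9-yl acetate | CC(=O)O[C@@H]1[C@@]2(C)CC=C(CO)[C@]1(CO)[C@H]([C@H](C)CCC=C(C)C)CC2 | intermediate
22 | (1R,5R,8S,9R)-1,2-diformyl-5-methyl-8-[(2R)-6-methylhept-5-en-2-yl]bicyclo[3.3.1]non-2-en-9-yl acetate (CNP0299929.2) | CC(=O)O[C@@H]1[C@@]2(C)CC=C(C=O)[C@]1(C=O)[C@H]([C@H](C)CCC=C(C)C)CC2 | target

## Step count and risks

Total step count: 13. Longest linear sequence: 13 steps (1 → 22).

Steps most likely to fail:

1. Step 8 (key step). The excited enol may cycloadd through the other enol tautomer or in the crossed sense, or decay without capturing the unactivated 1,1-disubstituted alkene, and the facial discrimination at C5 may be low.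

2. Step 9. The aldol addition may revert (retro-aldol) before dehydration, and the hindered tertiary α-hydroxy ester may undergo substitution or fragmentation in place of clean elimination. The fallback sets out from 15 and returns at 17. Double deprotonation (KN(SiMe3)2, 2.2 equiv, THF, −78 °C) and O-sulfonylation of the more reactive α-keto ester enolate with N-(5-chloropyridin-2-yl)-bis(trifluoromethanesulfonyl)imide should give tert-butyl (3R,6S)-3-[(3Z)-4-methoxy-4-oxo-3-(trifluoromethylsulfonyloxy)but-3-enyl]-3-methyl-6-[(2R)-6-methylhept-5-en-2-yl]-2-oxocyclohexane-1-carboxylate F1. Intramolecular palladium-catalysed α-alkenylation of the remaining β-keto ester enolate (Pd2(dba)3, P(tBu)3, K3PO4, toluene, 80 °C) should then form C1–C2 with the C2=C3 double bond already in place and give 17 without any dehydration.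

3. Step 7. Proton transfer or O-acylation may compete with C-acylation at the terminal carbanion, and the tricarbonyl product may cyclise to a pyranone during acidic work-up. The fallback sets out from 11 and returns at 13. Stepwise silylation (Me3SiCl, Et3N; then LiN(iPr)2, Me3SiCl, THF, −78 °C) should give the bis(trimethylsilyl) dienol ether of 11 F2 (a 1-tert-butoxy-1,3-bis(trimethylsilyloxy)buta-1,3-diene). Its terminal carbon should be acylated by methyl chlorooxoacetate (CH2Cl2, −78 °C, vinylogous Mukaiyama-type acylation) to give 13 after neutral aqueous work-up.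

Further compounds
F1 | step 9 | tert-butyl (3R,6S)-3-[(3Z)-4-methoxy-4-oxo-3-(trifluoromethylsulfonyloxy)but-3-enyl]-3-methyl-6-[(2R)-6-methylhept-5-en-2-yl]-2-oxocyclohexane-1-carboxylate | O=C1[C@@](C)(C/C=C(\OS(=O)(=O)C(F)(F)F)C(=O)OC)CC[C@@H]([C@H](C)CCC=C(C)C)C1C(=O)OC(C)(C)C
F2 | step 7 | bis(trimethylsilyl) dienol ether of 11 (1-tert-butoxy-1,3-bis(trimethylsilyloxy)buta-1,3-diene bearing the C8 unit at C2) | C=C(O[Si](C)(C)C)C(=C(OC(C)(C)C)O[Si](C)(C)C)[C@H]([C@H](C)CCC=C(C)C)CCC(C)=C
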